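The diaryl ether bond is cut between the carbon of ring A (the monohydroxy arene) that is meta to both chain and hydroxyl and the central oxygen of ring B (the 1,2,3-trioxygenated arene). One Pd-catalysed intramolecular O-arylation closes the 20-membered ring (three ring A atoms, the ether O, four ring B atoms, twelve CH2) as the only ring-forming event. It exploits that this oxygen lies between two oxygenated carbons and para to the chain: as a 2,6-dimethoxy-4-alkylphenol it can only be O-arylated. The precursor is open-chain 4-[12-(3-chloro-5-methoxyphenyl)dodecyl]-2,6-dimethoxyphenol, assembled in two steps from three commercial pieces; its chloride survives both bromide-selective couplings.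

Key step: step 3

Remark: the target has no stereocentre and is achiral, so no step has to set or protect configuration.

Step 1
Reactants: 1 1-bromo-3-chloro-5-methoxybenzene; 2 12-bromododec-1-ene
Product: 4 1-chloro-3-(dodec-11-en-1-yl)-5-methoxybenzene, via arylmagnesium bromide 3 (not isolated)
Conditions: Mg turnings, LiCl, THF, rt; then slow addition to 2, Fe(acac)3 (5 mol %), TMEDA, THF, 0 °C
Reagents that add atoms: none
Why: Magnesium inserts into the C–Br bond only, and the iron-catalysed Kumada-type aryl–alkyl coupling should then join the Grignard carbon to the primary bromide while the aryl chloride, which does not couple with aryl Grignards under iron catalysis, and the remote terminal alkene stay intact.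

Step 2
Reactants: 4 1-chloro-3-(dodec-11-en-1-yl)-5-methoxybenzene; 5 4-bromo-2,6-dimethoxyphenol
Product: 7 4-[12-(3-chloro-5-methoxyphenyl)dodecyl]-2,6-dimethoxyphenol, via B-alkyl-9-BBN 6 (not isolated)
Conditions: 9-BBN (1.1 equiv), THF, 0 °C to rt; then 5, Pd(dppf)Cl2 (5 mol %), aq K3PO4 (3 equiv), THF/DMF, 65 °C
Reagents that add atoms: none
Why: Anti-Markovnikov hydroboration with 9-BBN followed by B-alkyl Suzuki–Miyaura coupling should join the terminal carbon to C4 of the bromophenol, since Pd(dppf) inserts into C–Br but not into the unactivated C–Cl bond at this temperature and the phenol is simply carried as its phenoxide.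

Step 3
Reactants: 7 4-[12-(3-chloro-5-methoxyphenyl)dodecyl]-2,6-dimethoxyphenol
Product: 8 macrocyclic diaryl ether trimethyl ether (the target with its three hydroxyls as methoxy groups)
Conditions: Pd(OAc)2 (10 mol %), tBuXPhos (15 mol %), K3PO4 (3 equiv), toluene, 100 °C, 7 added by syringe pump over 12 h (final 2 mM)
Reagents that add atoms: none
Why: L·Pd(0) (L = bulky di-tert-butyl biarylphosphine) should add oxidatively into the only C–Cl bond, the one on ring A; phosphate then exchanges chloride for the tethered ring B phenoxide, and the hindered ligand forces C–O reductive elimination from the aryl(aryloxo)palladium(II) species. The closest known reaction type is the Buchwald–Hartwig-type Pd-catalysed diaryl ether synthesis from aryl chlorides and ortho,ortho-disubstituted phenols, run here intramolecularly under pseudo-high dilution in the manner of Ullmann macrocyclisations of cyclophane diaryl ethers. The 20-membered ring (ring A bridged meta, ring B bridged para, the ether O, twelve CH2) closes head-to-tail through the new C(ring A)–O bond, with little strain because the C12 tether spans the meta/para ether geometry freely. No stereocentre is formed. The step needs ring closure to beat intermolecular etherification, which slow addition at low stationary concentration secures, and O- over C-arylation, which the substrate secures because both ortho positions of the phenol carry methoxy groups and the para position carries the chain; the aryl methyl ethers are inert.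

Step 4
Reactants: 8 macrocyclic diaryl ether trimethyl ether
Product: 9 CNP0314249.0 (target)
Conditions: BBr3 (6 equiv), CH2Cl2, −78 °C to rt; then MeOH, H2O
Reagents that add atoms: none
Why: Lewis acid-mediated aryl methyl ether cleavage (BBr3 demethylation: O–B complexation, then bromide attack at methyl) should free all three phenols, the diaryl ether and the saturated chain being inert, and aqueous work-up hydrolyses the aryl borates.

Compound list
1 | 1-bromo-3-chloro-5-methoxybenzene | COc1cc(Cl)cc(Br)c1 | starting material
2 | 12-bromododec-1-ene | BrCCCCCCCCCCC=C | starting material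
3 | (3-chloro-5-methoxyphenyl)magnesium bromide, formed in the flask | COc1cc(Cl)cc([Mg]Br)c1 | intermediate
4 | 1-chloro-3-(dodec-11-en-1-yl)-5-methoxybenzene | COc1cc(Cl)cc(CCCCCCCCCCC=C)c1 | intermediate
5 | 4-bromo-2,6-dimethoxyphenol | COc1cc(Br)cc(OC)c1O | starting material
6 | 9-[12-(3-chloro-5-methoxyphenyl)dodecyl]-9-borabicyclo[3.3.1]nonane, formed in the flask | COc1cc(Cl)cc(CCCCCCCCCCCCB2C3CCCC2CCC3)c1 | intermediate
7 | 4-[12-(3-chloro-5-methoxyphenyl)dodecyl]-2,6-dimethoxyphenol | COc1cc(Cl)cc(CCCCCCCCCCCCc2cc(OC)c(O)c(OC)c2)c1 | intermediate
8 | macrocyclic diaryl ether trimethyl ether (20-membered meta,para-cyclophane; ring A 5-methoxy, ring B 2,6-dimethoxy around the ether oxygen) | COc1cc2cc(c1)Oc1c(OC)cc(cc1OC)CCCCCCCCCCCC2 | intermediate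
9 | CNP0314249.0 | Oc1cc2cc(c1)Oc1c(O)cc(cc1O)CCCCCCCCCCCC2 | target

Total step count: 4. Longest linear sequence: 4 steps (1 to 9).

Steps most likely to fail

Step 3. Ring closure may lose to intermolecular etherification (oligomers) at the dilution the catalyst tolerates, or C–O reductive elimination may be slowed by chelation of the 2,6-dimethoxyphenoxide so that hydrodechlorination takes over. The fallback sets out from 7 and replaces the Pd(0) nucleophile–electrophile coupling by a room-temperature Cu(II)-mediated oxidative coupling of two nucleophiles. Miyaura borylation of the aryl chloride (B2pin2, Pd2(dba)3, XPhos, KOAc, dioxane, 100 °C) should give the pinacol boronate F1. Transesterification with excess methylboronic acid (acetone, 0.1 M aq HCl, rt, then evaporation) should give the boronic acid F2. Chan–Lam macrocyclisation of F2 (Cu(OAc)2, pyridine, Et3N, 4 Å MS, CH2Cl2, air, rt, 2 mM) should return to the route at 8.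

Step 2. Oxidative addition into the electron-rich bromophenoxide may be slow, so that protodeboronation or β-hydride elimination of the alkylborane, or partial activation of the C–Cl bond, competes. The fallback sets out from 4 and builds the same bond by olefin metathesis instead of cross-coupling. Cross-metathesis with 4-vinyl-2,6-dimethoxyphenol ((H2IMes)(PCy3)Cl2Ru=CHPh, CH2Cl2, 40 °C) should give the (E)-styrene F3. Diimide reduction (TsNHNH2, NaOAc, THF/H2O, reflux) should saturate the alkene without touching the C–Cl bond and return to the route at 7.

Step 1. Homocoupling of the aryl Grignard, β-hydride elimination at the alkyl–iron stage or migration of the terminal double bond may erode the coupling. The fallback sets out from 1 and uses a bromide-selective B-alkyl Suzuki–Miyaura coupling instead. Commercial dodeca-1,11-diene (3–4 equiv) is monohydroborated with 9-BBN (THF, rt) to the alkenylborane F4. Coupling of F4 with 1 (Pd(dppf)Cl2, aq K3PO4, THF, 60 °C) should return to the route at 4, the aryl chloride again staying untouched.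

Further compounds
F1 | step 3 | 2,6-dimethoxy-4-{12-[3-methoxy-5-(4,4,5,5-tetramethyl-1,3,2-dioxaborolan-2-yl)phenyl]dodecyl}phenol | COc1cc(cc(CCCCCCCCCCCCc2cc(OC)c(O)c(OC)c2)c1)B1OC(C)(C)C(C)(C)O1
F2 | step 3 | {3-[12-(4-hydroxy-3,5-dimethoxyphenyl)dodecyl]-5-methoxyphenyl}boronic acid | COc1cc(cc(CCCCCCCCCCCCc2cc(OC)c(O)c(OC)c2)c1)B(O)O
F3 | step 2 | 4-[(E)-12-(3-chloro-5-methoxyphenyl)dodec-1-en-1-yl]-2,6-dimethoxyphenol | COc1cc(Cl)cc(CCCCCCCCCC/C=C/c2cc(OC)c(O)c(OC)c2)c1
F4 | step 1 | 9-(dodec-11-en-1-yl)-9-borabicyclo[3.3.1]nonane | C=CCCCCCCCCCCB1C2CCCC1CCC2
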